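Whatever leaves the starting material should reappear as target or idle complex. That sum is my invariant, and in the delta run at 15.0 min it falls short by 4.2 percentage points, so something beyond target is forming unseen.

the same everywhere: gas phase 29 mM (held)
- beta: starting material 0.50 M; catalyst 5 mM; the very flask that is asked about, followed so far
- delta: starting material 0.75 M; catalyst 5 mM; run made earlier
- flask: starting material 0.50 M; catalyst 5.0 mM; time 15 min

beta run (percent of the starting material charged)

| time / s | target / % | idle complex / % | starting material / % |
|---|---|---|---|
| 15.0 | 1.1 | 1.1 | 100.4 |
| 30.0 | 1.0 | 0.6 | 100.4 |
| 50.0 | 0.6 | 0 | 99.3 |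
| 60.0 | 2.6 | 0 | 98.3 |
| 80.0 | 2.5 | 0 | 96.6 |
| 90.0 | 3.7 | 0 | 96.7 |
| 120 | 3.5 | 0.1 | 96.0 |

delta run (percent of the starting material charged)

| time / min | target / % | idle complex / % | starting material / % |
|---|---|---|---|
| 2.00 | 3.8 | 0.5 | 96.6 |
| 4.00 | 8.5 | 0.4 | 91.5 |
| 6.00 | 12.3 | 0.2 | 87.5 |
| 8.00 | 15.4 | 0.5 | 82.7 |
| 10.0 | 19.3 | 0.2 | 79.2 |
| 12.0 | 21.1 | 0 | 75.0 |
| 15.0 | 25.4 | 0 | 70.4 |

(standard deviation of a reading: 0.5 percentage points)

* the target and idle complex together standing at 15 min, as a percentage of the starting material charged
* the change that raises the amount of target and idle complex together at 15 min, in percent of the starting material charged most ("none" if none brings more than 2 percentage points) (dusk / winter / dawn / none)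
* amount of target and idle complex together at 15 min, in percent of the starting material charged, after winter

- dusk: doubling the transfer coefficient of the gas phase, all else as stated
- winter: doubling the saturation concentration of gas phase, all else as stated
- dawn: doubling the amount of catalyst, all else as stated

- amounts and yields of target count idle complex too
- at the start none of the gas phase is in solution

In the beta flask the starting material still reads 100.4% at 30.0 s, while the gas phase enters solution from nothing, so I take the rate to follow dissolved gas. Supply grows with the gap to saturation and use grows with the dissolved level, so I expect the two to balance soon, and as an approximation I freeze the level at one share of saturation, although use must ease as the starting material falls. On that approximation the starting material decays with a pseudo-first-order constant. I call it kobs, the fractional loss of starting material per unit time after the lag, and beta between 50.0 s and 120 s gives 0.0290 min⁻¹.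

That reading rests on a few points of loss, with a scatter of 0.5 points, so I test it on the delta run, whose whole course gives 0.0234 min⁻¹. This is lower. It may be scatter, but more starting material should also use gas faster and press the level down. Taken as real, the ratio u of use to supply in beta is 0.909.

Carried to 15 min, kobs leaves 65.9% of the starting material in the beta flask. Subtracting the delta loss, read at a similar conversion, gives my y of 29.9%. Doubling saturation doubles the frozen level at any u, so kobs doubles, and if the loss doubles with the target, winter gives 47.9%. Dawn also doubles the use of gas, so kobs gains a factor of 1.35, and dusk gains 1.31, both below 2, so I choose winter.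

The forecast, which parts from me on the last two answers, gives 26%, dawn and 27%, calling the flask “catalyst-limited and roughly zero order in gas”.

The simulation gives 29.7%, winter with a gain of 18 points, and 48.2%.

    target → over-reaction product B (k = 1.30 × 10⁻⁶ s⁻¹)
    gas phase ⇌ dissolved gas, rate k2*(csat - [dissolved gas]) (kL = 0.0180 s⁻¹)
    catalyst + target ⇌ idle complex (K = 2.10 M⁻¹, k = 0.0610 M⁻¹ s⁻¹)
    target → over-reaction product A (k = 4.00 × 10⁻⁴ s⁻¹)
    starting material + dissolved gas + catalyst → catalyst + target (k = 6.80 M⁻² s⁻¹)

With kobs I expected 65.9% of the starting material left in this flask, and it holds 64%. For the same charge left until 1.0 h, kobs gives 17.9% against the simulated 14%. Dissolved gas in this flask is not truly frozen: it climbs from 0.0145 M at 1.50 min to 0.0196 M at 15.0 min, still below its saturation of 29 mM. The slow passage of gas phase into dissolved gas is part of the reason y stays low: with that passage made fast, the run gives 41.4% instead of 29.7%. What y keeps at 15 min rests on the early reading together with the way back from idle complex to catalyst and target: without that way back the run gives 16.3%, and read at 150 min it gives 7.44%.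

The readings were generated by integration on assumed constants; scatter was added.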